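**Retrosynthetic overview**

1. Target ⇒ NaBH4 reduction of the C4 ketone of a free-phenolic flavan-(4→6)-dihydroflavonol ⇒ hydrogenolysis of its hexabenzyl ether, which carries a bromine cap on C6 of the upper unit.
2. Interflavan C4–C6 bond ⇒ Friedel–Crafts union of the bromine-capped (2S,3R)-flavan-3,4-diol (cation precursor, upper unit) with the (2R,3R)-dihydroflavonol (nucleophile, lower unit); 3,4-trans by attack anti to the 3-OH.
3. Both dihydroflavonol enantiomers ⇒ one isolated potassium chalcone phenoxide by the key C–O bond-forming step: catalyst-controlled oxa-Michael closure of ring C (O1–C2) with in-flask C3 hydroxylation (C3–O), run once with each catalyst enantiomer.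
4. Chalcone ⇒ Claisen–Schmidt condensation of 3,4-di-O-benzylgallacetophenone with 4-(benzyloxy)benzaldehyde.
5. Ring order: ring C of each monomer is closed first, then the two flavanoid units are joined; no ring is made after the union.

The target is read as: lower unit (2R,3S,4R), upper unit (2S,3R,4S), both 2,3-trans-3,4-trans.

The sense of induction of the new cyclisation must be found by experiment; a test reaction assigns one catalyst enantiomer to the (2R,3R) series and the other to the (2S,3S) series.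

The catalyst in steps 4 and 5 is the simplified Maruoka phase-transfer catalyst, which is sold in both mirror-image forms.

**Route**

Step 1
Reactants: 1 1-(2,3,4-trihydroxyphenyl)ethan-1-one (gallacetophenone)
Product: 2 1-[3,4-bis(benzyloxy)-2-hydroxyphenyl]ethan-1-one
Conditions: BnBr (2.1 equiv), K2CO3 (2.2 equiv), acetone, reflux, 8 h
Reagents that add atoms: benzyl bromide, BrCc1ccccc1
Why: Williamson ether synthesis in which the 3- and 4-OH are alkylated while the 2-OH, held in a hydrogen bond to the acetyl carbonyl, stays free for the later ring closure; no stereocentre is formed.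

Step 2
Reactants: 2 1-[3,4-bis(benzyloxy)-2-hydroxyphenyl]ethan-1-one, 3 4-(benzyloxy)benzaldehyde
Product: 4 (E)-1-[3,4-bis(benzyloxy)-2-hydroxyphenyl]-3-[4-(benzyloxy)phenyl]prop-2-en-1-one
Conditions: KOH (50% aq., 4 equiv), EtOH, rt, 36 h; then 1 M HCl; recrystallised
Reagents that add atoms: none
Why: Claisen–Schmidt (crossed aldol) condensation of a methyl ketone with a non-enolisable aldehyde, dehydration giving only the conjugated (E)-enone; no stereocentre is formed.

Step 3
Reactants: 4 (E)-1-[3,4-bis(benzyloxy)-2-hydroxyphenyl]-3-[4-(benzyloxy)phenyl]prop-2-en-1-one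
Product: 5 potassium 2,3-bis(benzyloxy)-6-{(E)-3-[4-(benzyloxy)phenyl]prop-2-enoyl}phenolate
Conditions: KN(SiMe3)2 (1.00 equiv, 0.5 M in toluene), toluene, −40 → 0 °C; pentane; filtered under argon, washed with pentane, dried in vacuo
Reagents that add atoms: potassium bis(trimethylsilyl)amide, C[Si](C)(C)[N-][Si](C)(C)C.[K+]
Why: Acid–base salt formation in which the silylamide deprotonates the chelated phenol quantitatively, and the salt is isolated once, free of hexamethyldisilazane and of any proton source, and divided between the two catalyst runs; it is stable on storage because the ring-closed enolate is the minor, reversible partner of the conjugated phenoxide; no stereocentre is formed.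

Step 4
Reactants: 5 potassium 2,3-bis(benzyloxy)-6-{(E)-3-[4-(benzyloxy)phenyl]prop-2-enoyl}phenolate
Product: 7 (2R,3R)-7,8-bis(benzyloxy)-2-[4-(benzyloxy)phenyl]-3-hydroxy-2,3-dihydro-4H-chromen-4-one, via flavanone enolate 6 (not isolated)
Conditions: 4,4-dibutyl-2,6-bis(3,4,5-trifluorophenyl)-4,5-dihydro-3H-dinaphtho[2,1-c:1',2'-e]azepinium bromide (5 mol %, whichever enantiomer leads to the 2R,3R series), (±)-trans-3-phenyl-2-(phenylsulfonyl)oxaziridine (1.3 equiv), toluene, −20 °C, 24 h; cold 0.5 M HCl work-up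
Reagents that add atoms: (±)-trans-3-phenyl-2-(phenylsulfonyl)oxaziridine (Davis oxaziridine), O=S(=O)(c1ccccc1)N1OC1c1ccccc1
Why: Proposed new method: an enantioselective Algar–Flynn–Oyamada-type oxa-Michael/α-hydroxylation cascade under chiral ion-pair (phase-transfer) catalysis, in which the suspended potassium phenoxide 5 enters solution only as its ion pair with the axially chiral ammonium cation, closes ring C there by 6-endo-trig oxa-Michael addition (O1–C2 bond), and the resulting enolate 6, which has no proton source and could otherwise only reopen, is trapped irreversibly by electrophilic oxygen transfer from the N-sulfonyloxaziridine to the enolate face anti to the C2 aryl group (C3–O bond, 2,3-trans), so that C2 is fixed under catalyst control either in the ring closure or, if that is reversible, by faster trapping of one enolate ion pair; the closest known reactions are the racemic Algar–Flynn–Oyamada reaction with NaOH/H2O2, the catalytic asymmetric oxa-Michael cyclisation of 2'-hydroxychalcones to flavanones and the ammonium-enolate α-hydroxylation of β-keto esters with oxaziridines, whose merger into a one-flask enantioselective chalcone-to-dihydroflavonol conversion has not been described.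

Step 5
Reactants: 5 potassium 2,3-bis(benzyloxy)-6-{(E)-3-[4-(benzyloxy)phenyl]prop-2-enoyl}phenolate
Product: 9 (2S,3S)-7,8-bis(benzyloxy)-2-[4-(benzyloxy)phenyl]-3-hydroxy-2,3-dihydro-4H-chromen-4-one, via flavanone enolate 8 (not isolated)
Conditions: 4,4-dibutyl-2,6-bis(3,4,5-trifluorophenyl)-4,5-dihydro-3H-dinaphtho[2,1-c:1',2'-e]azepinium bromide (5 mol %, whichever enantiomer leads to the 2S,3S series), (±)-trans-3-phenyl-2-(phenylsulfonyl)oxaziridine (1.3 equiv), toluene, −20 °C, 24 h; cold 0.5 M HCl work-up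
Reagents that add atoms: (±)-trans-3-phenyl-2-(phenylsulfonyl)oxaziridine (Davis oxaziridine), O=S(=O)(c1ccccc1)N1OC1c1ccccc1
Why: Proposed new method: the same oxa-Michael/α-hydroxylation cascade run on the second half of salt 5 with the mirror-image ammonium catalyst, so that ion-pair-controlled ring closure sets C2 in the opposite sense and anti oxygen transfer to enolate 8 again gives the 2,3-trans product, here (2S,3S); closest known reaction types as in step 4 (Algar–Flynn–Oyamada reaction, asymmetric oxa-Michael cyclisation to flavanones, enolate hydroxylation with N-sulfonyloxaziridines).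

Step 6
Reactants: 9 (2S,3S)-7,8-bis(benzyloxy)-2-[4-(benzyloxy)phenyl]-3-hydroxy-2,3-dihydro-4H-chromen-4-one
Product: 10 (2S,3S)-7,8-bis(benzyloxy)-2-[4-(benzyloxy)phenyl]-6-bromo-3-hydroxy-2,3-dihydro-4H-chromen-4-one
Conditions: NBS (1.05 equiv), MeCN, 0 °C → rt, dark
Reagents that add atoms: N-bromosuccinimide, O=C1CCC(=O)N1Br
Why: Electrophilic aromatic bromination at C6, which is para to O1, ortho to the 7-benzyloxy group and the only free ring A carbon not ortho to the carbonyl-bearing carbon, so it is attacked in preference to the singly activated ring B; the bromine blocks C6 of the future electrophile and the stereocentres are untouched.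

Step 7
Reactants: 10 (2S,3S)-7,8-bis(benzyloxy)-2-[4-(benzyloxy)phenyl]-6-bromo-3-hydroxy-2,3-dihydro-4H-chromen-4-one
Product: 11 (2S,3R,4S)-7,8-bis(benzyloxy)-2-[4-(benzyloxy)phenyl]-6-bromo-3,4-dihydro-2H-chromene-3,4-diol
Conditions: NaBH4 (2 equiv), THF/MeOH 4:1, 0 °C, 1 h
Reagents that add atoms: none
Why: Borohydride reduction of the aryl ketone, giving mainly the 3,4-trans (4S) alcohol by axial hydride delivery; because C4 is ionised in step 8, any 4-epimer converges on the same cation.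

Step 8
Reactants: 11 (2S,3R,4S)-7,8-bis(benzyloxy)-2-[4-(benzyloxy)phenyl]-6-bromo-3,4-dihydro-2H-chromene-3,4-diol, 7 (2R,3R)-7,8-bis(benzyloxy)-2-[4-(benzyloxy)phenyl]-3-hydroxy-2,3-dihydro-4H-chromen-4-one
Product: 13 (2R,3R)-7,8-bis(benzyloxy)-6-{(2S,3R,4S)-7,8-bis(benzyloxy)-2-[4-(benzyloxy)phenyl]-6-bromo-3-hydroxy-3,4-dihydro-2H-chromen-4-yl}-2-[4-(benzyloxy)phenyl]-3-hydroxy-2,3-dihydro-4H-chromen-4-one, via benzylic C4 cation 12 (not isolated)
Conditions: 7 (3 equiv, excess recovered), Bi(OTf)3 (10 mol %), CH2Cl2/HFIP 4:1, 4 Å MS, −20 → 0 °C; Et3N quench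
Reagents that add atoms: none
Why: Friedel–Crafts alkylation with a benzylic alcohol, in which Bi(OTf)3 in the cation-stabilising solvent HFIP ionises 11 to the O1/O7-stabilised cation 12, which cannot self-condense because its own C6 carries bromine, and C6 of 7 (para to O1, ortho to 7-OBn) attacks the face anti to the 3-OH, setting the new C4 stereocentre 3,4-trans (4S, 2,4-cis) as is usual for 2,3-trans flavan-4-yl cations.

Step 9
Reactants: 13 (2R,3R)-7,8-bis(benzyloxy)-6-{(2S,3R,4S)-7,8-bis(benzyloxy)-2-[4-(benzyloxy)phenyl]-6-bromo-3-hydroxy-3,4-dihydro-2H-chromen-4-yl}-2-[4-(benzyloxy)phenyl]-3-hydroxy-2,3-dihydro-4H-chromen-4-one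
Product: 14 (2R,3R)-3,7,8-trihydroxy-2-(4-hydroxyphenyl)-6-[(2S,3R,4S)-3,7,8-trihydroxy-2-(4-hydroxyphenyl)-3,4-dihydro-2H-chromen-4-yl]-2,3-dihydro-4H-chromen-4-one
Conditions: H2 (1 atm), Pd(OH)2/C, NaOAc (1.5 equiv), THF/MeOH 1:1, rt; filtered under argon
Reagents that add atoms: none
Why: Catalytic hydrogenolysis that cleaves the six benzyl aryl ethers and, with NaOAc as HBr acceptor, hydrodebrominates C6, while the conjugated aryl ketone and the cyclic secondary benzylic C2–O1 bonds survive these mild conditions, so no stereocentre is touched.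

Step 10
Reactants: 14 (2R,3R)-3,7,8-trihydroxy-2-(4-hydroxyphenyl)-6-[(2S,3R,4S)-3,7,8-trihydroxy-2-(4-hydroxyphenyl)-3,4-dihydro-2H-chromen-4-yl]-2,3-dihydro-4H-chromen-4-one
Product: 15 (2R,3S,4R)-2-(4-hydroxyphenyl)-6-[(2S,3R,4S)-3,7,8-trihydroxy-2-(4-hydroxyphenyl)-3,4-dihydro-2H-chromen-4-yl]-3,4-dihydro-2H-chromene-3,4,7,8-tetrol (the target)
Conditions: NaBH4 (6 equiv), EtOH, 0 °C → rt, argon; AcOH to pH 6; gel chromatography (LH-20 type, EtOH)
Reagents that add atoms: none
Why: Borohydride reduction of a free-phenolic 2,3-trans-dihydroflavonol, the classical route to flavan-3,4-diols, in which axial hydride addition to C4 gives the all-equatorial 2,3-trans-3,4-trans (4R) diol; the near-neutral work-up protects the acid-labile benzylic 4-OH.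

**Compound list**

1 | 1-(2,3,4-trihydroxyphenyl)ethan-1-one (gallacetophenone) | CC(=O)c1ccc(O)c(O)c1O | starting material
2 | 1-[3,4-bis(benzyloxy)-2-hydroxyphenyl]ethan-1-one | CC(=O)c1ccc(OCc2ccccc2)c(OCc2ccccc2)c1O | intermediate
3 | 4-(benzyloxy)benzaldehyde | O=Cc1ccc(OCc2ccccc2)cc1 | starting material
4 | (E)-1-[3,4-bis(benzyloxy)-2-hydroxyphenyl]-3-[4-(benzyloxy)phenyl]prop-2-en-1-one | O=C(/C=C/c1ccc(OCc2ccccc2)cc1)c1ccc(OCc2ccccc2)c(OCc2ccccc2)c1O | intermediate
5 | potassium 2,3-bis(benzyloxy)-6-{(E)-3-[4-(benzyloxy)phenyl]prop-2-enoyl}phenolate (potassium phenoxide of 4, isolated salt) | O=C(/C=C/c1ccc(OCc2ccccc2)cc1)c1ccc(OCc2ccccc2)c(OCc2ccccc2)c1[O-].[K+] | intermediate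
6 | potassium (2S)-7,8-bis(benzyloxy)-2-[4-(benzyloxy)phenyl]-2H-chromen-4-olate (flavanone enolate, reacts as its ion pair with the catalyst cation, not isolated) | C(c1ccccc1)Oc1ccc([C@H]2Oc3c(ccc(OCc4ccccc4)c3OCc3ccccc3)C([O-])=C2)cc1.[K+] | intermediate
7 | (2R,3R)-7,8-bis(benzyloxy)-2-[4-(benzyloxy)phenyl]-3-hydroxy-2,3-dihydro-4H-chromen-4-one | C(c1ccccc1)Oc1ccc([C@H]2Oc3c(ccc(OCc4ccccc4)c3OCc3ccccc3)C(=O)[C@@H]2O)cc1 | intermediate
8 | potassium (2R)-7,8-bis(benzyloxy)-2-[4-(benzyloxy)phenyl]-2H-chromen-4-olate (flavanone enolate, reacts as its ion pair with the catalyst cation, not isolated) | C(c1ccccc1)Oc1ccc([C@@H]2Oc3c(ccc(OCc4ccccc4)c3OCc3ccccc3)C([O-])=C2)cc1.[K+] | intermediate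
9 | (2S,3S)-7,8-bis(benzyloxy)-2-[4-(benzyloxy)phenyl]-3-hydroxy-2,3-dihydro-4H-chromen-4-one | C(c1ccccc1)Oc1ccc([C@@H]2Oc3c(ccc(OCc4ccccc4)c3OCc3ccccc3)C(=O)[C@H]2O)cc1 | intermediate
10 | (2S,3S)-7,8-bis(benzyloxy)-2-[4-(benzyloxy)phenyl]-6-bromo-3-hydroxy-2,3-dihydro-4H-chromen-4-one | C(c1ccccc1)Oc1ccc([C@@H]2Oc3c(cc(Br)c(OCc4ccccc4)c3OCc3ccccc3)C(=O)[C@H]2O)cc1 | intermediate
11 | (2S,3R,4S)-7,8-bis(benzyloxy)-2-[4-(benzyloxy)phenyl]-6-bromo-3,4-dihydro-2H-chromene-3,4-diol | C(c1ccccc1)Oc1ccc([C@@H]2Oc3c(cc(Br)c(OCc4ccccc4)c3OCc3ccccc3)[C@H](O)[C@H]2O)cc1 | intermediate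
12 | (2S,3R)-7,8-bis(benzyloxy)-2-[4-(benzyloxy)phenyl]-6-bromo-3-hydroxy-3,4-dihydro-2H-chromen-4-ylium (benzylic C4 cation, counter-ion from the Bi(OTf)3 catalyst, not isolated) | C(c1ccccc1)Oc1ccc([C@@H]2Oc3c(cc(Br)c(OCc4ccccc4)c3OCc3ccccc3)[CH+][C@H]2O)cc1 | intermediate
13 | (2R,3R)-7,8-bis(benzyloxy)-6-{(2S,3R,4S)-7,8-bis(benzyloxy)-2-[4-(benzyloxy)phenyl]-6-bromo-3-hydroxy-3,4-dihydro-2H-chromen-4-yl}-2-[4-(benzyloxy)phenyl]-3-hydroxy-2,3-dihydro-4H-chromen-4-one | C(c1ccccc1)Oc1ccc([C@H]2Oc3c(cc([C@H]4c5cc(Br)c(OCc6ccccc6)c(OCc6ccccc6)c5O[C@@H](c5ccc(OCc6ccccc6)cc5)[C@@H]4O)c(OCc4ccccc4)c3OCc3ccccc3)C(=O)[C@@H]2O)cc1 | intermediate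
14 | (2R,3R)-3,7,8-trihydroxy-2-(4-hydroxyphenyl)-6-[(2S,3R,4S)-3,7,8-trihydroxy-2-(4-hydroxyphenyl)-3,4-dihydro-2H-chromen-4-yl]-2,3-dihydro-4H-chromen-4-one | Oc1ccc([C@H]2Oc3c(cc([C@H]4c5ccc(O)c(O)c5O[C@@H](c5ccc(O)cc5)[C@@H]4O)c(O)c3O)C(=O)[C@@H]2O)cc1 | intermediate
15 | (2R,3S,4R)-2-(4-hydroxyphenyl)-6-[(2S,3R,4S)-3,7,8-trihydroxy-2-(4-hydroxyphenyl)-3,4-dihydro-2H-chromen-4-yl]-3,4-dihydro-2H-chromene-3,4,7,8-tetrol (CNP0391561.6) | Oc1ccc([C@H]2Oc3c(cc([C@H]4c5ccc(O)c(O)c5O[C@@H](c5ccc(O)cc5)[C@@H]4O)c(O)c3O)[C@@H](O)[C@@H]2O)cc1 | target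

**Step count and risks**

Total step count: 10. Longest linear sequence: 9 steps (1, 2, 3, 5, 6, 7, 8, 9, 10); step 4 is the short branch that joins at step 8.

Steps most likely to fail:

Step 4 (and its mirror-image twin, step 5), the proposed new cyclisation. The ring-closed enolate is only a minor equilibrium partner of the phenoxide, so the cascade may be slow. Any potassium salt that dissolves without the chiral cation would react racemically. The enantioselectivity is unknown, and over-oxidation to the flavonol is possible. The fallback uses known chemistry and sets out from 4. The classical Algar–Flynn–Oyamada reaction (NaOH, 30% H2O2, MeOH/THF, 0 °C, stopped at the dihydroflavonol stage) gives the racemic 2,3-trans-dihydroflavonol, which is a 1:1 mixture of 7 and 9. Preparative chromatography on an amylose tris(3,5-dimethylphenylcarbamate) chiral stationary phase separates the two. Because the route needs both enantiomers, nothing is discarded. The fallback replaces steps 3, 4 and 5 together, comes back to the route at 7 and at 9, and makes no compound outside the list.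

Step 8, the Friedel–Crafts union. Ring A of 7 is deactivated by its ketone, so cation 12 may be held at oxygen or decay before C-alkylation. The fallback sets out from 11 and closes ring C of the lower unit only after the interflavan bond exists. Cation 12 is generated as before (Bi(OTf)3, CH2Cl2/HFIP) but trapped with the small acetophenone 2, used in 10-fold excess and recovered, whose reacting carbon is para to its free phenol. This gives 1-{3,4-bis(benzyloxy)-5-[(2S,3R,4S)-7,8-bis(benzyloxy)-2-[4-(benzyloxy)phenyl]-6-bromo-3-hydroxy-3,4-dihydro-2H-chromen-4-yl]-2-hydroxyphenyl}ethan-1-one F1. Claisen–Schmidt condensation of this ketone with 3 (KOH, EtOH) gives the chalcone (E)-1-{3,4-bis(benzyloxy)-5-[(2S,3R,4S)-7,8-bis(benzyloxy)-2-[4-(benzyloxy)phenyl]-6-bromo-3-hydroxy-3,4-dihydro-2H-chromen-4-yl]-2-hydroxyphenyl}-3-[4-(benzyloxy)phenyl]prop-2-en-1-one F2. A classical Algar–Flynn–Oyamada ring closure (NaOH, H2O2, 0 °C) then gives two trans-dihydroflavonol diastereomers that differ only in the lower unit and are separable on silica. One is 13, where the fallback comes back to the route. The other is (2S,3S)-7,8-bis(benzyloxy)-6-{(2S,3R,4S)-7,8-bis(benzyloxy)-2-[4-(benzyloxy)phenyl]-6-bromo-3-hydroxy-3,4-dihydro-2H-chromen-4-yl}-2-[4-(benzyloxy)phenyl]-3-hydroxy-2,3-dihydro-4H-chromen-4-one F3, which is removed.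

Step 10, the final reduction. The substrate is a free hexaphenol in a basic borohydride medium: pyrogallol phenoxides are air-sensitive, borate complexes complicate isolation, and a 4-epimer cannot easily be removed from the polar product. The fallback sets out from 13 and reverses the order of the last two operations. NaBH4 in THF/MeOH at 0 °C reduces the ketone while the phenols are still benzylated, giving (2R,3S,4R)-7,8-bis(benzyloxy)-6-{(2S,3R,4S)-7,8-bis(benzyloxy)-2-[4-(benzyloxy)phenyl]-6-bromo-3-hydroxy-3,4-dihydro-2H-chromen-4-yl}-2-[4-(benzyloxy)phenyl]-3,4-dihydro-2H-chromene-3,4-diol F4. This compound can be purified on silica and freed of any 4-epimer. Hydrogenolysis (H2, Pd(OH)2/C, NaOAc, EtOAc/MeOH, short contact time in a neutral medium to spare the benzylic 4-OH) then removes the six benzyl groups and the bromine. The fallback comes back to the route at 15.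

**Further compounds**

F0 | step 4 | none | none
F1 | step 8 | 1-{3,4-bis(benzyloxy)-5-[(2S,3R,4S)-7,8-bis(benzyloxy)-2-[4-(benzyloxy)phenyl]-6-bromo-3-hydroxy-3,4-dihydro-2H-chromen-4-yl]-2-hydroxyphenyl}ethan-1-one | CC(=O)c1cc([C@H]2c3cc(Br)c(OCc4ccccc4)c(OCc4ccccc4)c3O[C@@H](c3ccc(OCc4ccccc4)cc3)[C@@H]2O)c(OCc2ccccc2)c(OCc2ccccc2)c1O
F2 | step 8 | (E)-1-{3,4-bis(benzyloxy)-5-[(2S,3R,4S)-7,8-bis(benzyloxy)-2-[4-(benzyloxy)phenyl]-6-bromo-3-hydroxy-3,4-dihydro-2H-chromen-4-yl]-2-hydroxyphenyl}-3-[4-(benzyloxy)phenyl]prop-2-en-1-one | O=C(/C=C/c1ccc(OCc2ccccc2)cc1)c1cc([C@H]2c3cc(Br)c(OCc4ccccc4)c(OCc4ccccc4)c3O[C@@H](c3ccc(OCc4ccccc4)cc3)[C@@H]2O)c(OCc2ccccc2)c(OCc2ccccc2)c1O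
F3 | step 8 | (2S,3S)-7,8-bis(benzyloxy)-6-{(2S,3R,4S)-7,8-bis(benzyloxy)-2-[4-(benzyloxy)phenyl]-6-bromo-3-hydroxy-3,4-dihydro-2H-chromen-4-yl}-2-[4-(benzyloxy)phenyl]-3-hydroxy-2,3-dihydro-4H-chromen-4-one | C(c1ccccc1)Oc1ccc([C@@H]2Oc3c(cc([C@H]4c5cc(Br)c(OCc6ccccc6)c(OCc6ccccc6)c5O[C@@H](c5ccc(OCc6ccccc6)cc5)[C@@H]4O)c(OCc4ccccc4)c3OCc3ccccc3)C(=O)[C@H]2O)cc1
F4 | step 10 | (2R,3S,4R)-7,8-bis(benzyloxy)-6-{(2S,3R,4S)-7,8-bis(benzyloxy)-2-[4-(benzyloxy)phenyl]-6-bromo-3-hydroxy-3,4-dihydro-2H-chromen-4-yl}-2-[4-(benzyloxy)phenyl]-3,4-dihydro-2H-chromene-3,4-diol | C(c1ccccc1)Oc1ccc([C@H]2Oc3c(cc([C@H]4c5cc(Br)c(OCc6ccccc6)c(OCc6ccccc6)c5O[C@@H](c5ccc(OCc6ccccc6)cc5)[C@@H]4O)c(OCc4ccccc4)c3OCc3ccccc3)[C@@H](O)[C@@H]2O)cc1
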